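**Retrosynthetic overview**

1. The strategy rests on the γ-lactone ring O1–C2–C3–C4–C5. C5 is a fully substituted carbinol carbon bearing CHCl2 and the CH2 link to C3 of the isocoumarin, and C2–C3–C4 is a pyruvate unit, so the lactone is the aldol of a three-carbon keto acid with a side-chain dichloromethyl ketone.
2. Target ⇐ 8-O-methyl ether 14 ⇐ α-keto lactone 13 (C3=O) ⇐ α-methylene lactone 11 (C3=CH2), where the methylene stands in for the pyruvate carbonyl.
3. Lactone 11 ⇐ dichloromethyl ketone 7 + 2-(ethoxycarbonyl)allylboronate 9. This forms C4–C5 and O1–C2 and sets the C5 stereocentre.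
4. Ketone 7 ⇐ 6,8-dimethoxy-3-methylisocoumarin 3 + dichloroacetaldehyde (lateral aldol, then oxidation); 3 ⇐ 2,4-dimethoxybenzoic acid + isopropenyl acetate (C–H annulation).
5. Ring order: the benzene ring comes with acid 1, the pyranone ring is closed in step 1, and the lactone ring is closed last, in step 5.

Key step: step 5

Assumption: the (S)-enantiomer of the binaphthol catalyst is taken to deliver the allyl group to the Si face of ketone 7 (chair with CHCl2 equatorial); if the first experiment shows the opposite sense, the (R)-catalyst is used with no other change.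

**Route**

Step 1
Reactants: 1 2,4-dimethoxybenzoic acid; 2 isopropenyl acetate
Product: 3 6,8-dimethoxy-3-methyl-1H-isochromen-1-one
Conditions: [Cp*RhCl2]2 (2.5 mol %), Cu(OAc)2·H2O (2.1 equiv), toluene, 110 °C
Reagents that add atoms: none
Why: Carboxylate-directed C–H activation with oxidative annulation, in which the only free ortho C–H of 1 is rhodated, the enol acetate inserts with the aryl group on its CH2 terminus, C–O bond formation and loss of acetic acid give the 3-methylisocoumarin, and Cu(OAc)2 returns monovalent rhodium to the trivalent state.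

Step 2
Reactants: 3 6,8-dimethoxy-3-methyl-1H-isochromen-1-one; 4 dichloroacetaldehyde
Product: 6 rac-3-(3,3-dichloro-2-hydroxypropyl)-6,8-dimethoxy-1H-isochromen-1-one, via lithiated isocoumarin 5 (not isolated)
Conditions: LiN(i-Pr)2 (1.1 equiv), THF, −78 °C; then freshly distilled anhydrous 4, −78 °C; AcOH quench at −78 °C
Reagents that add atoms: none
Why: Vinylogous lateral metalation followed by aldol addition, in which the 3-methyl group is acidified through C3=C4 and the aryl lactone carbonyl as the 6-methyl group of a 2-pyranone is, the exocyclic anion should add to the very electrophilic aldehyde faster than it deprotonates it, and the cold acidic quench avoids retro-aldol and epoxide formation; the new carbinol centre forms as a racemate and is removed in step 3.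

Step 3
Reactants: 6 rac-3-(3,3-dichloro-2-hydroxypropyl)-6,8-dimethoxy-1H-isochromen-1-one
Product: 7 3-(3,3-dichloro-2-oxopropyl)-6,8-dimethoxy-1H-isochromen-1-one
Conditions: Dess–Martin periodinane (1.3 equiv), CH2Cl2, 0 °C to rt
Reagents that add atoms: none
Why: Dess–Martin oxidation of a secondary alcohol under neutral, non-basic conditions, which tolerates the dichloromethyl group and avoids enolate chemistry at the activated CH2.

Step 4
Reactants: 8 ethyl 2-(bromomethyl)acrylate
Product: 9 ethyl 2-[(4,4,5,5-tetramethyl-1,3,2-dioxaborolan-2-yl)methyl]acrylate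
Conditions: B2pin2 (1.1 equiv), Pd2(dba)3 (1 mol %), THF, 50 °C
Reagents that add atoms: bis(pinacolato)diboron, CC1(C)OB(OC1(C)C)B1OC(C)(C)C(C)(C)O1
Why: Palladium-catalysed allylic borylation (oxidative addition of the allylic bromide to zerovalent palladium, transmetalation with B2pin2, reductive elimination), a known way to 2-(alkoxycarbonyl)allylboronates.

Step 5
Reactants: 7 3-(3,3-dichloro-2-oxopropyl)-6,8-dimethoxy-1H-isochromen-1-one; 9 ethyl 2-[(4,4,5,5-tetramethyl-1,3,2-dioxaborolan-2-yl)methyl]acrylate
Product: 11 (5R)-5-(dichloromethyl)-5-[(6,8-dimethoxy-1-oxo-1H-isochromen-3-yl)methyl]-3-methylideneoxolan-2-one, via tertiary pinacol borate 10 (not isolated)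
Conditions: 9 (1.5 equiv), (S)-3,3'-dibromo-1,1'-bi-2-naphthol (20 mol %), t-BuOH (2 equiv), toluene–PhCF3 (1:3), rt to 40 °C; then TsOH·H2O (10 mol %), rt
Reagents that add atoms: none
Why: Proposed new method: exchange of one boron–oxygen bond of 9 for a binaphthol oxygen (helped by t-BuOH) should give a more Lewis-acidic allylboron species that binds the carbonyl oxygen of 7 and transfers the allyl group through a closed six-membered chair transition state with allyl transposition, so that the former =CH2 carbon of 9 becomes C4 bonded to C5. The closest known reactions are the binaphthol-catalysed enantioselective allylboration of ketones and the addition of 2-(alkoxycarbonyl)allylboronates to carbonyl compounds with lactonisation, whose combination on an α,α-dichloromethyl ketone has not been tested. The lactone ring closes by 5-exo-trig attack of the tertiary borate oxygen of 10 on the ethyl ester (O1–C2), driven to completion by catalytic TsOH. The C5 stereocentre is set by the catalyst: with CHCl2 equatorial and the isocoumarinylmethyl group axial in the chair, the (S)-binaphthol is expected to leave the Si face of the ketone open, which gives (R)-C5. The step needs 1,2-addition without enolisation of the doubly activated CH2 and without attack on the isocoumarin lactone, which the neutral, non-basic boron reagent and the high electrophilicity of the dichloromethyl ketone should secure, while the low nucleophilicity of the ester-substituted boronate keeps the uncatalysed background slow.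

Step 6
Reactants: 11 (5R)-5-(dichloromethyl)-5-[(6,8-dimethoxy-1-oxo-1H-isochromen-3-yl)methyl]-3-methylideneoxolan-2-one
Product: 13 (5S)-5-(dichloromethyl)-5-[(6,8-dimethoxy-1-oxo-1H-isochromen-3-yl)methyl]oxolane-2,3-dione, via diol 12 (not isolated)
Conditions: OsO4 (2 mol %), NaIO4 (3 equiv), 2,6-lutidine (2 equiv), dioxane–H2O (3:1), 0 °C to rt
Reagents that add atoms: sodium periodate, [Na+].[O-]I(=O)(=O)=O (terminal oxidant, its oxygen reaches C3 through osmium tetroxide, O=[Os](=O)(=O)=O)
Why: Lemieux–Johnson oxidation, in which OsO4 should dihydroxylate the unhindered exocyclic 1,1-disubstituted alkene in preference to the trisubstituted C3=C4 bond held in the conjugated pyranone, NaIO4 cleaves diol 12 and reoxidises osmium, and 2,6-lutidine limits over-oxidation; the quaternary centre is untouched, and its descriptor changes only because C4 now outranks the isocoumarinylmethyl group.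

Step 7
Reactants: 13 (5S)-5-(dichloromethyl)-5-[(6,8-dimethoxy-1-oxo-1H-isochromen-3-yl)methyl]oxolane-2,3-dione
Product: 14 (3S,5R)-5-(dichloromethyl)-3-hydroxy-5-[(6,8-dimethoxy-1-oxo-1H-isochromen-3-yl)methyl]oxolan-2-one
Conditions: NaBH4 (0.5 equiv), THF–MeOH (4:1), −78 °C; then H2O
Reagents that add atoms: none
Why: Borohydride reduction of the activated ketone of an α-keto lactone, in which hydride is expected to reach C3 from the ring face away from the CHCl2 group on C5 (bulk and electrostatic repulsion of the two chlorines), so that the new hydroxyl lies cis to CHCl2 and C3 is set as (S) by 1,3-substrate control.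

Step 8
Reactants: 14 (3S,5R)-5-(dichloromethyl)-3-hydroxy-5-[(6,8-dimethoxy-1-oxo-1H-isochromen-3-yl)methyl]oxolan-2-one
Product: 15 (3S,5R)-5-(dichloromethyl)-3-hydroxy-5-[(8-hydroxy-6-methoxy-1-oxo-1H-isochromen-3-yl)methyl]oxolan-2-one
Conditions: BCl3 (3 equiv), CH2Cl2, −78 to 0 °C; then H2O
Reagents that add atoms: none
Why: Chelation-directed Lewis acid ether cleavage, in which BCl3 bridges the lactone carbonyl C1=O and the peri 8-methoxy oxygen so that chloride removes only that methyl group, while the 6-methoxy group, both lactones, the CHCl2 group and the two stereocentres are left alone.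

**Compound list**

1 | 2,4-dimethoxybenzoic acid | COc1ccc(C(=O)O)c(OC)c1 | starting material
2 | isopropenyl acetate | CC(=C)OC(C)=O | starting material
3 | 6,8-dimethoxy-3-methyl-1H-isochromen-1-one | COc1cc(OC)c2c(=O)oc(C)cc2c1 | intermediate
4 | dichloroacetaldehyde | O=CC(Cl)Cl | starting material
5 | 3-(lithiomethyl)-6,8-dimethoxy-1H-isochromen-1-one | [Li]Cc1cc2cc(OC)cc(OC)c2c(=O)o1 | intermediate (not isolated)
6 | rac-3-(3,3-dichloro-2-hydroxypropyl)-6,8-dimethoxy-1H-isochromen-1-one | COc1cc(OC)c2c(=O)oc(CC(O)C(Cl)Cl)cc2c1 | intermediate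
7 | 3-(3,3-dichloro-2-oxopropyl)-6,8-dimethoxy-1H-isochromen-1-one | COc1cc(OC)c2c(=O)oc(CC(=O)C(Cl)Cl)cc2c1 | intermediate
8 | ethyl 2-(bromomethyl)acrylate | C=C(CBr)C(=O)OCC | starting material
9 | ethyl 2-[(4,4,5,5-tetramethyl-1,3,2-dioxaborolan-2-yl)methyl]acrylate | C=C(CB1OC(C)(C)C(C)(C)O1)C(=O)OCC | intermediate
10 | ethyl (4R)-4-(dichloromethyl)-5-(6,8-dimethoxy-1-oxo-1H-isochromen-3-yl)-2-methylidene-4-[(4,4,5,5-tetramethyl-1,3,2-dioxaborolan-2-yl)oxy]pentanoate | COc1cc(OC)c2c(=O)oc(C[C@@](OB3OC(C)(C)C(C)(C)O3)(C(Cl)Cl)CC(=C)C(=O)OCC)cc2c1 | intermediate (not isolated)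
11 | (5R)-5-(dichloromethyl)-5-[(6,8-dimethoxy-1-oxo-1H-isochromen-3-yl)methyl]-3-methylideneoxolan-2-one | COc1cc(OC)c2c(=O)oc(C[C@@]3(C(Cl)Cl)CC(=C)C(=O)O3)cc2c1 | intermediate
12 | (5R)-5-(dichloromethyl)-3-hydroxy-3-(hydroxymethyl)-5-[(6,8-dimethoxy-1-oxo-1H-isochromen-3-yl)methyl]oxolan-2-one, both C3 epimers | COc1cc(OC)c2c(=O)oc(C[C@@]3(C(Cl)Cl)CC(O)(CO)C(=O)O3)cc2c1 | intermediate (not isolated)
13 | (5S)-5-(dichloromethyl)-5-[(6,8-dimethoxy-1-oxo-1H-isochromen-3-yl)methyl]oxolane-2,3-dione | COc1cc(OC)c2c(=O)oc(C[C@@]3(C(Cl)Cl)CC(=O)C(=O)O3)cc2c1 | intermediate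
14 | (3S,5R)-5-(dichloromethyl)-3-hydroxy-5-[(6,8-dimethoxy-1-oxo-1H-isochromen-3-yl)methyl]oxolan-2-one | COc1cc(OC)c2c(=O)oc(C[C@@]3(C(Cl)Cl)C[C@H](O)C(=O)O3)cc2c1 | intermediate
15 | (3S,5R)-5-(dichloromethyl)-3-hydroxy-5-[(8-hydroxy-6-methoxy-1-oxo-1H-isochromen-3-yl)methyl]oxolan-2-one | COc1cc(O)c2c(=O)oc(C[C@@]3(C(Cl)Cl)C[C@H](O)C(=O)O3)cc2c1 | target

**Step count**

Total: 8 steps. Longest linear sequence: 7 steps (steps 1, 2, 3, 5, 6, 7, 8); step 4 is a one-step side branch.

**Steps most likely to fail**

Step 5. Ligand exchange at the pinacol boronate may be too slow and the ester-substituted allyl group too weakly nucleophilic for catalytic turnover. The catalyst may also discriminate poorly between the CHCl2 and isocoumarinylmethyl flanks, and ketone 7 may enolise instead of adding. The fallback uses known chemistry and sets out from ketone 7 and bromide 8, leaving out step 4. Indium-mediated Barbier 2-(ethoxycarbonyl)allylation (indium powder, THF–H2O, rt) followed by treatment with catalytic TsOH should give the racemic α-methylene lactone F1. Preparative HPLC on a chiral stationary phase then separates the (5S)-enantiomer F2 and returns the route to 11.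

Step 7. Facial selectivity of hydride delivery may be poor or reversed, because the two substituents on C5 differ only moderately in size and the ring is nearly flat. The fallback sets out from 13 and corrects the carbinol by inversion instead of by selective reduction. The reduction is run as above, the (3R,5R)-epimer F3 is separated by chromatography and subjected to Mitsunobu inversion (4-nitrobenzoic acid, PPh3, DIAD, THF, 0 °C to rt) to give the (3S,5R) 4-nitrobenzoate F4. Mild methanolysis (NaN3, MeOH, 40 °C) then returns the route to 14. If F3 is the main product, all material passes through this inversion.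

Step 6. Osmylation may also take place at the electron-rich C3=C4 bond of the isocoumarin or at the enol form of the keto lactone, and periodate may cleave the keto lactone further. The fallback sets out from 11 and uses a nucleophilic oxidant that only the electron-poor exocyclic alkene accepts. Weitz–Scheffer-type epoxidation (anhydrous t-BuOOH, DBU, CH2Cl2, 0 °C to rt) should give the spiro-epoxide F5. Periodic acid (H5IO6, THF–H2O, rt) then opens and cleaves it with loss of formaldehyde and returns the route to 13.

**Further compounds**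

F1 | step 5 | racemic 5-(dichloromethyl)-5-[(6,8-dimethoxy-1-oxo-1H-isochromen-3-yl)methyl]-3-methylideneoxolan-2-one | COc1cc(OC)c2c(=O)oc(CC3(C(Cl)Cl)CC(=C)C(=O)O3)cc2c1
F2 | step 5 | (5S)-5-(dichloromethyl)-5-[(6,8-dimethoxy-1-oxo-1H-isochromen-3-yl)methyl]-3-methylideneoxolan-2-one | COc1cc(OC)c2c(=O)oc(C[C@]3(C(Cl)Cl)CC(=C)C(=O)O3)cc2c1
F3 | step 7 | (3R,5R)-5-(dichloromethyl)-3-hydroxy-5-[(6,8-dimethoxy-1-oxo-1H-isochromen-3-yl)methyl]oxolan-2-one | COc1cc(OC)c2c(=O)oc(C[C@@]3(C(Cl)Cl)C[C@@H](O)C(=O)O3)cc2c1
F4 | step 7 | (3S,5R)-5-(dichloromethyl)-5-[(6,8-dimethoxy-1-oxo-1H-isochromen-3-yl)methyl]-2-oxooxolan-3-yl 4-nitrobenzoate | COc1cc(OC)c2c(=O)oc(C[C@@]3(C(Cl)Cl)C[C@H](OC(=O)c4ccc(cc4)[N+](=O)[O-])C(=O)O3)cc2c1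
F5 | step 6 | 6-(dichloromethyl)-6-[(6,8-dimethoxy-1-oxo-1H-isochromen-3-yl)methyl]-1,5-dioxaspiro[2.4]heptan-4-one, quaternary carbon as in 11, both epimers at the spiro carbon | COc1cc(OC)c2c(=O)oc(C[C@@]3(C(Cl)Cl)CC4(CO4)C(=O)O3)cc2c1
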